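**Plan**

1. Retrosynthesis: after removal of eight benzyl groups, cut the C3–carboxyl bond (enol triflate carbonylation, alkene then moved from C2=C3 to C3=C4), then cut both bonds that join ring A to ring B, C4–C4a and C8a–C1.
2. The double cut leaves a 3,4-bis(benzyloxy)aryne (C4a≡C8a) and an acyclic 2-silyloxy-1,3-diene, the silyl dienol ether of the Knoevenagel adduct of 3,4-bis(benzyloxy)benzaldehyde with the acetoacetate of protected (R)-danshensu.
3. Enabling feature: the C8 oxygen of ring A sits directly beside ring-fusion carbon C8a, so the aryne is a 3-alkoxyaryne, electrophilic at the distal carbon (C4a); in ring B, C4 (next to C3, a masked ketone) is the nucleophilic diene terminus and the aryl-bearing C1 is the other terminus.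
4. Forward: side-chain alcohol and diene (steps 1–4) and aryne precursor (steps 5–8) are made separately; ring B is then closed onto the preformed ring A in one [4+2] event (step 9); the C3 carboxyl enters with the second danshensu unit (steps 10–11), the alkene is shifted (step 12) and all benzyl groups are removed (step 13).
5. Stereochemistry: both side-chain centres come from (R)-danshensu (chiral pool); C1 is set in the cycloaddition under control of the α-acyloxy ester on the diene; C2 is set trans to C1 by thermodynamic protonation.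

Key step: step 9

Remark: atom numbers are those of the dihydronaphthalene core (C1 aryl-bearing, C2/C3 ester-bearing, C4 vinylic CH, C4a/C8a ring fusion, C7/C8 oxygenated). R* is the tribenzyl danshensu residue (2R)-1-(benzyloxy)-3-[3,4-bis(benzyloxy)phenyl]-1-oxopropan-2-yl, bound through O2. Sodium (R)-danshensu is assumed to be commercial.

**Route**

Step 1
Reactants: 1 sodium (R)-danshensu [sodium (2R)-3-(3,4-dihydroxyphenyl)-2-hydroxypropanoate]; 2 benzyl bromide
Product: 3 benzyl (2R)-3-[3,4-bis(benzyloxy)phenyl]-2-hydroxypropanoate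
Conditions: BnBr (3.3 equiv), K2CO3, DMF, rt
Reagents that add atoms: benzyl bromide (2), BrCc1ccccc1
Why: Carbonate ionises only the carboxylic acid and the two phenols, so SN2 O-alkylation (Williamson ether synthesis and carboxylate alkylation) should leave the secondary alcohol free and the stereocenter untouched.

Step 2
Reactants: 3 tribenzyl danshensu alcohol; 4 dioxinone [2,2,6-trimethyl-4H-1,3-dioxin-4-one]
Product: 6 R* 3-oxobutanoate, via acetylketene 5 (not isolated)
Conditions: xylene, 130 °C
Reagents that add atoms: 2,2,6-trimethyl-4H-1,3-dioxin-4-one (4), CC1=CC(=O)OC(C)(C)O1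
Why: Thermal retro-hetero-Diels–Alder cleavage of the dioxinone releases acetylketene, which the secondary alcohol traps (acetoacetylation) under neutral conditions that should not epimerise the α-acyloxy ester.

Step 3
Reactants: 6 acetoacetate; 7 aldehyde [3,4-bis(benzyloxy)benzaldehyde]
Product: 8 R* (2Z)-2-acetyl-3-[3,4-bis(benzyloxy)phenyl]prop-2-enoate
Conditions: piperidine (cat.), AcOH (cat.), PhMe, 4 Å MS, 50 °C
Reagents that add atoms: none
Why: Knoevenagel condensation at the doubly activated methylene gives the arylidene acetoacetate, for which the isomer with the aryl group cis to the ester and trans to the acetyl group (Z) is expected to be favoured under the equilibrating amine/acid conditions.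

Step 4
Reactants: 8 arylidene acetoacetate; 9 triisopropylsilyl triflate
Product: 10 R* (2Z)-2-[3,4-bis(benzyloxy)benzylidene]-3-[(triisopropylsilyl)oxy]but-3-enoate
Conditions: TIPSOTf, Et3N, CH2Cl2, 0 °C to rt
Reagents that add atoms: triisopropylsilyl triflate (9), CC(C)[Si](C(C)C)(C(C)C)OS(=O)(=O)C(F)(F)F
Why: The methyl group is the only enolisable position, so soft enolisation with a silyl triflate and amine (silyl enol ether formation) should give the cross-conjugated 2-silyloxy diene with the arylidene geometry retained.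

Step 5
Reactants: 7 aldehyde [3,4-bis(benzyloxy)benzaldehyde]; 11 mCPBA
Product: 13 phenol [3,4-bis(benzyloxy)phenol], via aryl formate 12 (not isolated)
Conditions: mCPBA, CH2Cl2, rt; then K2CO3, MeOH, rt
Reagents that add atoms: mCPBA (11), OOC(=O)c1cccc(Cl)c1
Why: Baeyer–Villiger oxidation of the electron-rich benzaldehyde proceeds with aryl migration (Dakin-type oxidation) and methanolysis of the aryl formate frees the phenol.

Step 6
Reactants: 13 phenol; 14 isopropyl isocyanate
Product: 15 carbamate [3,4-bis(benzyloxy)phenyl N-isopropylcarbamate]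
Conditions: i-PrNCO, Et3N (cat.), CH2Cl2, rt
Reagents that add atoms: isopropyl isocyanate (14), CC(C)N=C=O
Why: Amine-catalysed addition of the phenol to the isocyanate (carbamoylation) installs a directing group that can later be removed by mild base.

Step 7
Reactants: 15 carbamate; 16 chlorotrimethylsilane
Product: 20 2-silyl carbamate [3,4-bis(benzyloxy)-2-(trimethylsilyl)phenyl N-isopropylcarbamate], via N-silyl carbamate 17 (not isolated), via aryllithium 18 (not isolated), via N-silyl 2-silyl carbamate 19 (not isolated)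
Conditions: TBSOTf, TMEDA, Et2O, 0 °C to rt; n-BuLi, TMEDA, −78 °C; Me3SiCl, −78 °C to rt; aq. NaHSO4
Reagents that add atoms: chlorotrimethylsilane (16), C[Si](C)(C)Cl
Why: After in-situ N-silylation the carbamate directs lithiation (directed ortho-metalation) to C2, the position flanked by the carbamate and the 3-benzyloxy group, and the aryllithium is silylated; at −78 °C benzylic lithiation of the benzyl ethers should not compete.

Step 8
Reactants: 20 2-silyl carbamate; 21 N-phenylbis(trifluoromethanesulfonimide)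
Product: 23 aryne precursor [3,4-bis(benzyloxy)-2-(trimethylsilyl)phenyl trifluoromethanesulfonate], via 2-silylphenol 22 (not isolated)
Conditions: DBU, Et2NH, MeCN, 40 °C; then PhNTf2, rt
Reagents that add atoms: N-phenylbis(trifluoromethanesulfonimide) (21), O=S(=O)(N(c1ccccc1)S(=O)(=O)C(F)(F)F)C(F)(F)F
Why: DBU triggers E1cB loss of isopropyl isocyanate (trapped by Et2NH as a urea) and the phenoxide is sulfonylated by PhNTf2 (O-triflation), which should give the 2-silylaryl triflate without protodesilylation.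

Step 9
Reactants: 10 silyloxy diene; 23 aryne precursor
Product: 25 R* (1R)-7,8-bis(benzyloxy)-1-[3,4-bis(benzyloxy)phenyl]-3-[(triisopropylsilyl)oxy]-1,4-dihydronaphthalene-2-carboxylate, via aryne 24 (not isolated)
Conditions: CsF (2 equiv), MeCN/PhMe 1:3, rt, slow addition of 23 (1.3 equiv)
Reagents that add atoms: none
Why: Fluoride unmasks aryne 24, whose benzyloxy group beside the triple bond makes the distal carbon (future C4a) the electrophilic one; the CH2 terminus of the 2-silyloxy diene, its most nucleophilic carbon, bonds there first and the arylidene carbon then closes onto the carbon next to the benzyloxy group (future C8a) in a strongly asynchronous Diels–Alder reaction. The closest known reaction type is the aryne [4+2] cycloaddition of acyclic 2-silyloxy dienes and of acyclic dienes that carry a chiral acyl group. Ring B closes by this [4+2] cycloaddition, which in its stepwise limit is a 6-endo-trig attack of the aryl carbanion on the benzylic end of a silyloxyallyl cation. The only new stereocenter, C1, is controlled by the (R)-configured α-acyloxy ester on the diene, which is expected to shield one face of the s-cis diene so that the aryne adds to the face leading to the (1R) adduct; the (1S) epimer is a diastereomer and would be removed by chromatography. The step needs regioselectivity (secured by the benzyloxy group beside the triple bond and by the silyloxy group that polarises the diene), [4+2] over [2+2] or ene selectivity (secured by the aryl group lying outside the s-cis diene and by delocalisation of developing positive charge onto the electron-rich arylidene carbon) and survival of both silyl enol ethers towards fluoride (secured by the bulky triisopropylsilyl group).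

Step 10
Reactants: 25 cycloadduct; 21 N-phenylbis(trifluoromethanesulfonimide)
Product: 27 R* (1R)-7,8-bis(benzyloxy)-1-[3,4-bis(benzyloxy)phenyl]-3-{[(trifluoromethyl)sulfonyl]oxy}-1,4-dihydronaphthalene-2-carboxylate, via cesium enolate 26 (not isolated)
Conditions: CsF, PhNTf2, DME, rt; dilute HCl work-up
Reagents that add atoms: N-phenylbis(trifluoromethanesulfonimide) (21), O=S(=O)(N(c1ccccc1)S(=O)(=O)C(F)(F)F)C(F)(F)F
Why: Fluoride cleaves the silyl enol ether to the cesium enolate of the β-keto ester, which is O-sulfonylated by PhNTf2 (enol triflate formation); C1–H is not acidic in this enolate, so its configuration should be kept.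

Step 11
Reactants: 27 enol triflate; 3 tribenzyl danshensu alcohol (3 equiv); 28 carbon monoxide
Product: 29 bis(R*) (1R)-7,8-bis(benzyloxy)-1-[3,4-bis(benzyloxy)phenyl]-1,4-dihydronaphthalene-2,3-dicarboxylate
Conditions: Pd(OAc)2 (5 mol %), 1,3-bis(diphenylphosphino)propane, Et3N, CO (1 atm), DMF, 60 °C
Reagents that add atoms: carbon monoxide (28), [C-]#[O+]
Why: Oxidative addition of zerovalent palladium into the enol triflate, CO insertion and alcoholysis of the acylpalladium species by 3 (palladium-catalysed alkoxycarbonylation) should install the C3 ester with the second danshensu unit, the excess of 3 compensating for its hindered secondary hydroxyl group.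

Step 12
Reactants: 29 1,4-dihydro diester
Product: 30 bis(R*) (1R,2S)-7,8-bis(benzyloxy)-1-[3,4-bis(benzyloxy)phenyl]-1,2-dihydronaphthalene-2,3-dicarboxylate
Conditions: DBU (0.2 equiv), CH2Cl2, 0 °C to rt, argon
Reagents that add atoms: none
Why: Amidine-catalysed prototropic alkene isomerisation through the C2-ester dienolate formed at the C4 methylene should move the double bond into conjugation with ring A and relieve the cis-diester strain, the C1–H bond being held pseudo-equatorial and orthogonal to the π system by the pseudo-axial aryl group beside the C8 benzyloxy group, while reversible protonation at C2 settles to the trans (1R,2S) diester under thermodynamic control.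

Step 13
Reactants: 30 octabenzyl-protected target
Product: 31 target, bis[(1R)-1-carboxy-2-(3,4-dihydroxyphenyl)ethyl] (1R,2S)-1-(3,4-dihydroxyphenyl)-7,8-dihydroxy-1,2-dihydronaphthalene-2,3-dicarboxylate
Conditions: BCl3 (24 equiv), C6HMe5 (30 equiv), CH2Cl2, −78 to 0 °C; MeOH then H2O
Reagents that add atoms: none
Why: BCl3 cleaves the six aryl benzyl ethers and the two benzyl esters (Lewis-acid debenzylation) while pentamethylbenzene traps the benzyl cations, a non-reductive method that should spare the conjugated C3=C4 alkene, the secondary alkyl ester links and all four stereocenters.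

**Compound list**

1 | sodium (2R)-3-(3,4-dihydroxyphenyl)-2-hydroxypropanoate (sodium (R)-danshensu) | O[C@H](Cc1ccc(O)c(O)c1)C(=O)[O-].[Na+] | starting material
2 | benzyl bromide | BrCc1ccccc1 | starting material
3 | benzyl (2R)-3-[3,4-bis(benzyloxy)phenyl]-2-hydroxypropanoate | O[C@H](Cc1ccc(OCc2ccccc2)c(OCc2ccccc2)c1)C(=O)OCc1ccccc1 | intermediate
4 | 2,2,6-trimethyl-4H-1,3-dioxin-4-one | CC1=CC(=O)OC(C)(C)O1 | starting material
5 | acetylketene | CC(=O)C=C=O | intermediate
6 | R* 3-oxobutanoate | CC(=O)CC(=O)O[C@H](Cc1ccc(OCc2ccccc2)c(OCc2ccccc2)c1)C(=O)OCc1ccccc1 | intermediate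
7 | 3,4-bis(benzyloxy)benzaldehyde | O=Cc1ccc(OCc2ccccc2)c(OCc2ccccc2)c1 | starting material
8 | R* (2Z)-2-acetyl-3-[3,4-bis(benzyloxy)phenyl]prop-2-enoate | CC(=O)/C(C(=O)O[C@H](Cc1ccc(OCc2ccccc2)c(OCc2ccccc2)c1)C(=O)OCc1ccccc1)=C/c1ccc(OCc2ccccc2)c(OCc2ccccc2)c1 | intermediate
9 | triisopropylsilyl trifluoromethanesulfonate | CC(C)[Si](C(C)C)(C(C)C)OS(=O)(=O)C(F)(F)F | starting material
10 | R* (2Z)-2-[3,4-bis(benzyloxy)benzylidene]-3-[(triisopropylsilyl)oxy]but-3-enoate | C=C(O[Si](C(C)C)(C(C)C)C(C)C)/C(C(=O)O[C@H](Cc1ccc(OCc2ccccc2)c(OCc2ccccc2)c1)C(=O)OCc1ccccc1)=C/c1ccc(OCc2ccccc2)c(OCc2ccccc2)c1 | intermediate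
11 | 3-chloroperoxybenzoic acid (mCPBA) | OOC(=O)c1cccc(Cl)c1 | starting material
12 | 3,4-bis(benzyloxy)phenyl formate | O=COc1ccc(OCc2ccccc2)c(OCc2ccccc2)c1 | intermediate
13 | 3,4-bis(benzyloxy)phenol | Oc1ccc(OCc2ccccc2)c(OCc2ccccc2)c1 | intermediate
14 | isopropyl isocyanate | CC(C)N=C=O | starting material
15 | 3,4-bis(benzyloxy)phenyl N-isopropylcarbamate | CC(C)NC(=O)Oc1ccc(OCc2ccccc2)c(OCc2ccccc2)c1 | intermediate
16 | chlorotrimethylsilane | C[Si](C)(C)Cl | starting material
17 | 3,4-bis(benzyloxy)phenyl N-(tert-butyldimethylsilyl)-N-isopropylcarbamate | CC(C)N(C(=O)Oc1ccc(OCc2ccccc2)c(OCc2ccccc2)c1)[Si](C)(C)C(C)(C)C | intermediate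
18 | 2-lithio derivative of 17 (lithium at C2, between the carbamate and the 3-benzyloxy group) | [Li]c1c(OC(=O)N(C(C)C)[Si](C)(C)C(C)(C)C)ccc(OCc2ccccc2)c1OCc1ccccc1 | intermediate
19 | 3,4-bis(benzyloxy)-2-(trimethylsilyl)phenyl N-(tert-butyldimethylsilyl)-N-isopropylcarbamate | CC(C)N(C(=O)Oc1ccc(OCc2ccccc2)c(OCc2ccccc2)c1[Si](C)(C)C)[Si](C)(C)C(C)(C)C | intermediate
20 | 3,4-bis(benzyloxy)-2-(trimethylsilyl)phenyl N-isopropylcarbamate | CC(C)NC(=O)Oc1ccc(OCc2ccccc2)c(OCc2ccccc2)c1[Si](C)(C)C | intermediate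
21 | N-phenylbis(trifluoromethanesulfonimide) | O=S(=O)(N(c1ccccc1)S(=O)(=O)C(F)(F)F)C(F)(F)F | starting material
22 | 3,4-bis(benzyloxy)-2-(trimethylsilyl)phenol | Oc1ccc(OCc2ccccc2)c(OCc2ccccc2)c1[Si](C)(C)C | intermediate
23 | 3,4-bis(benzyloxy)-2-(trimethylsilyl)phenyl trifluoromethanesulfonate | O=S(=O)(Oc1ccc(OCc2ccccc2)c(OCc2ccccc2)c1[Si](C)(C)C)C(F)(F)F | intermediate
24 | 3,4-bis(benzyloxy)benzyne (1,2-didehydro-3,4-bis(benzyloxy)benzene) | C1=CC(OCc2ccccc2)=C(OCc2ccccc2)C#C1 | intermediate
25 | R* (1R)-7,8-bis(benzyloxy)-1-[3,4-bis(benzyloxy)phenyl]-3-[(triisopropylsilyl)oxy]-1,4-dihydronaphthalene-2-carboxylate | CC(C)[Si](OC1=C(C(=O)O[C@H](Cc2ccc(OCc3ccccc3)c(OCc3ccccc3)c2)C(=O)OCc2ccccc2)[C@H](c2ccc(OCc3ccccc3)c(OCc3ccccc3)c2)c2c(OCc3ccccc3)c(OCc3ccccc3)ccc2C1)(C(C)C)C(C)C | intermediate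
26 | cesium enolate of the corresponding β-keto ester (3-oxido-1,4-dihydronaphthalene-2-carboxylate) | [Cs+].[O-]C1=C(C(=O)O[C@H](Cc2ccc(OCc3ccccc3)c(OCc3ccccc3)c2)C(=O)OCc2ccccc2)[C@H](c2ccc(OCc3ccccc3)c(OCc3ccccc3)c2)c2c(OCc3ccccc3)c(OCc3ccccc3)ccc2C1 | intermediate
27 | R* (1R)-7,8-bis(benzyloxy)-1-[3,4-bis(benzyloxy)phenyl]-3-{[(trifluoromethyl)sulfonyl]oxy}-1,4-dihydronaphthalene-2-carboxylate | O=S(=O)(OC1=C(C(=O)O[C@H](Cc2ccc(OCc3ccccc3)c(OCc3ccccc3)c2)C(=O)OCc2ccccc2)[C@H](c2ccc(OCc3ccccc3)c(OCc3ccccc3)c2)c2c(OCc3ccccc3)c(OCc3ccccc3)ccc2C1)C(F)(F)F | intermediate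
28 | carbon monoxide | [C-]#[O+] | starting material
29 | bis(R*) (1R)-7,8-bis(benzyloxy)-1-[3,4-bis(benzyloxy)phenyl]-1,4-dihydronaphthalene-2,3-dicarboxylate | O=C(O[C@H](Cc1ccc(OCc3ccccc3)c(OCc3ccccc3)c1)C(=O)OCc1ccccc1)C1=C(C(=O)O[C@H](Cc2ccc(OCc3ccccc3)c(OCc3ccccc3)c2)C(=O)OCc2ccccc2)[C@H](c2ccc(OCc3ccccc3)c(OCc3ccccc3)c2)c2c(OCc3ccccc3)c(OCc3ccccc3)ccc2C1 | intermediate
30 | bis(R*) (1R,2S)-7,8-bis(benzyloxy)-1-[3,4-bis(benzyloxy)phenyl]-1,2-dihydronaphthalene-2,3-dicarboxylate | O=C(O[C@H](Cc1ccc(OCc3ccccc3)c(OCc3ccccc3)c1)C(=O)OCc1ccccc1)C1=Cc2ccc(OCc3ccccc3)c(OCc3ccccc3)c2[C@@H](c2ccc(OCc3ccccc3)c(OCc3ccccc3)c2)[C@@H]1C(=O)O[C@H](Cc1ccc(OCc3ccccc3)c(OCc3ccccc3)c1)C(=O)OCc1ccccc1 | intermediate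
31 | bis[(1R)-1-carboxy-2-(3,4-dihydroxyphenyl)ethyl] (1R,2S)-1-(3,4-dihydroxyphenyl)-7,8-dihydroxy-1,2-dihydronaphthalene-2,3-dicarboxylate (CNP0244800.2) | O=C(O[C@H](Cc1ccc(O)c(O)c1)C(=O)O)C1=Cc2ccc(O)c(O)c2[C@@H](c2ccc(O)c(O)c2)[C@@H]1C(=O)O[C@H](Cc1ccc(O)c(O)c1)C(=O)O | target

**Totals and risks**

Total step count: 13. Longest linear sequence: 9 steps (1–4 then 9–13; the aryne branch 5–8 then 9–13 is equally long).

Steps most likely to fail:

Step 9. The cycloaddition may show poor facial selectivity, because the α-acyloxy ester is a weak and fairly remote control element and its sense is only predicted; material may also be lost to [2+2] or ene pathways or to premature desilylation. Fallback: replace the internal control element by an N-acyl camphorsultam, an auxiliary class with a record in face-selective aryne cycloadditions of acyclic dienes. Setting out from 4, commercial bornane-10,2-sultam of the handedness that leads to the (1R) adduct would be acetoacetylated (xylene, 130 °C) to N-acetoacetyl sultam F1, condensed with 7 (piperidine, AcOH) to arylidene imide F2, silylated (TIPSOTf, Et3N) to silyloxy diene F3 and combined with 23 and CsF to give cycloadduct F4. TBAF/AcOH would then give enol imide F5, which on heating with alcohol 3 (PhMe, 100 °C) should transfer its β-keto acyl group through the acylketene to give β-keto ester F6 (enol form). NaH/PhNTf2 would convert F6 into triflate 27, where the route is rejoined. Both sultam antipodes are equally available, and the facial sense is to be established on the first run.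

Step 12. The base may also remove the doubly benzylic C1–H, causing loss of configuration at C1 or migration of the alkene towards C1, and adventitious oxidation may aromatise ring B. Fallback: shift the alkene before the second ester is in place. From 27, hydroxycarbonylation would give acid F7 (as in the fallback for step 11). As its carboxylate the C3 carboxyl group no longer activates C1–H, so Et3N or DBU (2 equiv) should move the alkene only through the C2-ester dienolate, giving the conjugated trans 1,2-dihydro acid F8. Steglich esterification of F8 with 3 (EDC·HCl, DMAP) rejoins the route at 30.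

Step 11. Alcoholysis of the acylpalladium intermediate by the hindered secondary alcohol may be slow, letting reduction or hydrolysis of the enol triflate take over. Fallback: separate the C–C bond formation from the esterification. From 27, hydroxycarbonylation (Pd(OAc)2, 1,3-bis(diphenylphosphino)propane, KOAc, CO, DMF, then aqueous work-up) would give acid F7, and Steglich esterification with 3 (EDC·HCl, DMAP, CH2Cl2) returns to 29.

Further compounds
F1 | step 9 | N-(3-oxobutanoyl)bornane-10,2-sultam (one enantiomer; sultam configuration not encoded in the SMILES of F1–F5) | CC1(C)C2CCC13CS(=O)(=O)N(C(=O)CC(C)=O)C3C2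
F2 | step 9 | N-{(2Z)-2-acetyl-3-[3,4-bis(benzyloxy)phenyl]prop-2-enoyl}bornane-10,2-sultam | CC1(C)C2CCC13CS(=O)(=O)N(C(=O)/C(=C\c4ccc(OCc5ccccc5)c(OCc5ccccc5)c4)C(C)=O)C3C2
F3 | step 9 | N-{(2Z)-2-[3,4-bis(benzyloxy)benzylidene]-3-[(triisopropylsilyl)oxy]but-3-enoyl}bornane-10,2-sultam | CC1(C)C2CCC13CS(=O)(=O)N(C(=O)/C(=C\c4ccc(OCc5ccccc5)c(OCc5ccccc5)c4)C(=C)O[Si](C(C)C)(C(C)C)C(C)C)C3C2
F4 | step 9 | N-{[(1R)-7,8-bis(benzyloxy)-1-[3,4-bis(benzyloxy)phenyl]-3-[(triisopropylsilyl)oxy]-1,4-dihydronaphthalen-2-yl]carbonyl}bornane-10,2-sultam | CC1(C)C2CCC13CS(=O)(=O)N(C(=O)C4=C(O[Si](C(C)C)(C(C)C)C(C)C)Cc5ccc(OCc6ccccc6)c(OCc6ccccc6)c5[C@H]4c4ccc(OCc5ccccc5)c(OCc5ccccc5)c4)C3C2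
F5 | step 9 | N-{[(1R)-7,8-bis(benzyloxy)-1-[3,4-bis(benzyloxy)phenyl]-3-hydroxy-1,4-dihydronaphthalen-2-yl]carbonyl}bornane-10,2-sultam (enol form of the β-keto imide) | CC1(C)C2CCC13CS(=O)(=O)N(C(=O)C4=C(O)Cc5ccc(OCc6ccccc6)c(OCc6ccccc6)c5[C@H]4c4ccc(OCc5ccccc5)c(OCc5ccccc5)c4)C3C2
F6 | step 9 | R* (1R)-7,8-bis(benzyloxy)-1-[3,4-bis(benzyloxy)phenyl]-3-hydroxy-1,4-dihydronaphthalene-2-carboxylate (enol form of the β-keto ester) | OC1=C(C(=O)O[C@H](Cc2ccc(OCc3ccccc3)c(OCc3ccccc3)c2)C(=O)OCc2ccccc2)[C@H](c2ccc(OCc3ccccc3)c(OCc3ccccc3)c2)c2c(OCc3ccccc3)c(OCc3ccccc3)ccc2C1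
F7 | step 11 | (1R)-7,8-bis(benzyloxy)-1-[3,4-bis(benzyloxy)phenyl]-2-(R*-oxycarbonyl)-1,4-dihydronaphthalene-3-carboxylic acid | OC(=O)C1=C(C(=O)O[C@H](Cc2ccc(OCc3ccccc3)c(OCc3ccccc3)c2)C(=O)OCc2ccccc2)[C@H](c2ccc(OCc3ccccc3)c(OCc3ccccc3)c2)c2c(OCc3ccccc3)c(OCc3ccccc3)ccc2C1
F8 | step 12 | (1R,2S)-7,8-bis(benzyloxy)-1-[3,4-bis(benzyloxy)phenyl]-2-(R*-oxycarbonyl)-1,2-dihydronaphthalene-3-carboxylic acid | OC(=O)C1=Cc2ccc(OCc3ccccc3)c(OCc3ccccc3)c2[C@@H](c2ccc(OCc3ccccc3)c(OCc3ccccc3)c2)[C@@H]1C(=O)O[C@H](Cc1ccc(OCc3ccccc3)c(OCc3ccccc3)c1)C(=O)OCc1ccccc1
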